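The target is disconnected at the C1–C8 bond, between the bridgehead CH and the bridging ketone, which completes the 1,3‑diketone C2(=O)–C1–C8(=O). A γ‑butyrolactone holds C8 as its carbonyl, C5–C6–C7 as its ring carbons, and its ring oxygen on benzylic C7, where C1 must end up. In one operation a methyl‑ketone enolate (C1) attacks the lactone carbonyl, a Claisen acyl transfer that closes the six‑membered ring C1–C2–C3–C4–C5–C8. Acid then ionises the freed veratryl carbinol, C1 captures C7 to close the five‑membered ring, and dehydration gives the methoxy‑enone. The precursor is a monocyclic α‑allyl lactone bearing an aldol side chain.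

Key step: step 8

Remark: locants C1–C8 are those of the bicyclo[3.2.1]octane core of the target (C1 bridgehead CH, C2 and C8 ketones, C3 OMe, C5 allyl, C6 methyl, C7 aryl); Ar = 3,4‑dimethoxyphenyl.
Assumption: the two side‑chain stereocentres created in step 7 should form unselectively and are erased in step 8, so they are left unassigned in 12, 13 and 14; equilibrating silylation of methoxyacetone is assumed to favour the methoxy‑side enol silane 11.

Step 1
Reactants: 1 3,4‑dimethoxybenzaldehyde; 2 (E)‑but‑2‑ene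
Product: 5 (1S,2S)‑1‑(3,4‑dimethoxyphenyl)‑2‑methylbut‑3‑en‑1‑ol, via (E)‑crotylpotassium 3 (not isolated), via (E)‑crotyldiisopinocampheylborane 4 (not isolated)
Conditions: 2, KOt‑Bu, n‑BuLi, THF, −78 to −45 °C; (−)‑Ipc2BOMe (from (+)‑α‑pinene), −78 °C; BF3·OEt2; then 1, −78 °C; NaOH, H2O2, rt
Reagents that add atoms: none
Why: Brown crotylboration through a closed chair transition state, in which the (E)‑crotyl geometry gives the anti relationship and the isopinocampheyl groups from (+)‑α‑pinene direct attack to the Si face of the aldehyde, should set (1S,2S).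

Step 2
Reactants: 5 (1S,2S)‑1‑(3,4‑dimethoxyphenyl)‑2‑methylbut‑3‑en‑1‑ol
Product: 6 (1S,2S)‑1‑(3,4‑dimethoxyphenyl)‑2‑methylbutane‑1,4‑diol
Conditions: 9‑BBN, THF, 0 °C to rt; then NaOH, H2O2
Reagents that add atoms: hydrogen peroxide, OO
Why: Anti‑Markovnikov hydroboration–oxidation of the terminal alkene should give the primary alcohol without touching either stereocentre.

Step 3
Reactants: 6 (1S,2S)‑1‑(3,4‑dimethoxyphenyl)‑2‑methylbutane‑1,4‑diol
Product: 7 (4S,5S)‑5‑(3,4‑dimethoxyphenyl)‑4‑methyldihydrofuran‑2(3H)‑one (trans lactone)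
Conditions: TEMPO (cat.), PhI(OAc)2, CH2Cl2, rt
Reagents that add atoms: none
Why: Oxoammonium oxidation is selective for the primary alcohol, and the aldehyde should close to the lactol and be oxidised on to the lactone (oxidative lactonisation of a 1,4‑diol) with the trans arrangement retained.

Step 4
Reactants: 7 (4S,5S)‑5‑(3,4‑dimethoxyphenyl)‑4‑methyldihydrofuran‑2(3H)‑one
Product: 8 (4S,5S)‑5‑(3,4‑dimethoxyphenyl)‑4‑methyl‑2‑oxotetrahydrofuran‑3‑carbaldehyde (C3 labile, largely the hydroxymethylene tautomer)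
Conditions: NaH, HCO2Et, THF, 0 °C to rt; then cold 1 M HCl
Reagents that add atoms: ethyl formate, CCOC=O
Why: Crossed Claisen condensation of the lactone enolate with a non‑enolisable formate is driven by deprotonation of the formyl lactone, and C4 and C5 are not acidic and stay intact.

Step 5
Reactants: 8 (4S,5S)‑5‑(3,4‑dimethoxyphenyl)‑4‑methyl‑2‑oxotetrahydrofuran‑3‑carbaldehyde
Product: 9 (3S,4S,5S)‑3‑allyl‑5‑(3,4‑dimethoxyphenyl)‑4‑methyl‑2‑oxotetrahydrofuran‑3‑carbaldehyde
Conditions: allyl methyl carbonate, Pd(PPh3)4 (5 mol%), THF, rt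
Reagents that add atoms: allyl methyl carbonate, C=CCOC(=O)OC
Why: Tsuji–Trost allylation of the stabilised formyl‑lactone enolate under neutral conditions should occur at carbon on the face anti to the adjacent 4‑methyl group, setting the quaternary centre (3S) with the formyl group cis to the methyl.

Step 6
Reactants: 10 methoxyacetone (1‑methoxypropan‑2‑one)
Product: 11 (Z)‑1‑methoxy‑2‑(trimethylsilyloxy)prop‑1‑ene
Conditions: Me3SiCl, NaI, Et3N, MeCN, rt; pentane extraction, distillation
Reagents that add atoms: chlorotrimethylsilane, C[Si](C)(C)Cl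
Why: Silyl enol ether formation through Me3SiI made in the flask, under equilibrating conditions, should favour the more substituted, oxygen‑stabilised enol ether on the methoxy side.

Step 7
Reactants: 9 (3S,4S,5S)‑3‑allyl‑5‑(3,4‑dimethoxyphenyl)‑4‑methyl‑2‑oxotetrahydrofuran‑3‑carbaldehyde; 11 (Z)‑1‑methoxy‑2‑(trimethylsilyloxy)prop‑1‑ene
Product: 12 (3S,4S,5S)‑3‑allyl‑5‑(3,4‑dimethoxyphenyl)‑3‑(1‑hydroxy‑2‑methoxy‑3‑oxobutyl)‑4‑methyldihydrofuran‑2(3H)‑one (mixture at the two side‑chain centres)
Conditions: Sc(OTf)3 (10 mol%), CH2Cl2, −78 to −40 °C; then 1 M HCl, THF, 0 °C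
Reagents that add atoms: none
Why: Mukaiyama aldol addition to the non‑enolisable aldehyde, with the regiochemistry fixed by the enol silane so that the methoxy‑bearing carbon (C3) bonds to the aldehyde carbon (C4); the two new centres need no control.

Step 8
Reactants: 12 (3S,4S,5S)‑3‑allyl‑5‑(3,4‑dimethoxyphenyl)‑3‑(1‑hydroxy‑2‑methoxy‑3‑oxobutyl)‑4‑methyldihydrofuran‑2(3H)‑one
Product: 15 Kadsurenin D [(1S,5S,6R,7R)‑5‑allyl‑7‑(3,4‑dimethoxyphenyl)‑3‑methoxy‑6‑methylbicyclo[3.2.1]oct‑3‑ene‑2,8‑dione], via cyclohexane‑1,3‑dione 13 (not isolated), via hydroxy diketone 14 (not isolated)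
Conditions: 12 added to LiN(i‑Pr)2 (3.2 equiv), THF, −78 to −30 °C; quench with CF3CO2H, solvent exchange; CF3CO2H/CH2Cl2, 0 °C to rt
Reagents that add atoms: none
Why: LiN(i‑Pr)2 should deprotonate the carbinol and, kinetically, the methyl group of the ketone (C3–H is flanked by the methoxy group and the alkoxide‑bearing carbon), and the enolate carbon C1 then adds to the lactone carbonyl C8 with expulsion of the C7 alkoxide, an intramolecular Claisen (Dieckmann‑type) acyl transfer that closes the six‑membered ring C1–C2–C3–C4–C5–C8 in a 6‑(enolexo)‑exo‑trig mode and is pulled forward by the stabilised 1,3‑dionate 13. CF3CO2H then ionises the freed 3,4‑dimethoxybenzylic carbinol and the dione enol is alkylated at C1 by the C7 cation, a 5‑(enolexo) closure onto the trigonal cation that forms the five‑membered ring C1–C7–C6–C5–C8 and with it the seven‑membered ring; the closest known type is the acid‑induced hydrobenzofuranoid‑to‑bicyclo[3.2.1]octanoid neolignan rearrangement. Acid‑catalysed loss of water from the β‑hydroxy ketone 14 (C4–OH, C3–H) installs the ring‑locked cis C3=C4 methoxy‑enone. C1 is fixed by the one‑carbon bridge, and C7 is set by approach of C1 to the cation face anti to the C6 methyl, which places the aryl group exo and trans to the endo methyl; C5 and C6 are carried unchanged from 12. The step needs C‑ rather than O‑alkylation, secured because benzylic ethers re‑ionise under the acid while the C–C bond does not, and it needs the cation to be trapped before it loses the C6 proton, secured by the intramolecular, strongly nucleophilic enol.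

Compound list
1 | 3,4‑dimethoxybenzaldehyde | COc1ccc(C=O)cc1OC | starting material
2 | (E)‑but‑2‑ene | C/C=C/C | starting material
3 | (E)‑crotylpotassium | C/C=C/[CH2-].[K+] | intermediate
4 | (E)‑crotyldiisopinocampheylborane, Ipc groups from (+)‑α‑pinene | C/C=C/CB([C@@H]1C[C@@H]2C[C@H]([C@H]1C)C2(C)C)[C@@H]1C[C@@H]2C[C@H]([C@H]1C)C2(C)C | intermediate
5 | (1S,2S)‑1‑(3,4‑dimethoxyphenyl)‑2‑methylbut‑3‑en‑1‑ol | C=C[C@H](C)[C@H](O)c1ccc(OC)c(OC)c1 | intermediate
6 | (1S,2S)‑1‑(3,4‑dimethoxyphenyl)‑2‑methylbutane‑1,4‑diol | OCC[C@H](C)[C@H](O)c1ccc(OC)c(OC)c1 | intermediate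
7 | (4S,5S)‑5‑(3,4‑dimethoxyphenyl)‑4‑methyldihydrofuran‑2(3H)‑one | O=C1C[C@H](C)[C@@H](c2ccc(OC)c(OC)c2)O1 | intermediate
8 | (4S,5S)‑5‑(3,4‑dimethoxyphenyl)‑4‑methyl‑2‑oxotetrahydrofuran‑3‑carbaldehyde (C3 labile) | O=CC1C(=O)O[C@H](c2ccc(OC)c(OC)c2)[C@H]1C | intermediate
9 | (3S,4S,5S)‑3‑allyl‑5‑(3,4‑dimethoxyphenyl)‑4‑methyl‑2‑oxotetrahydrofuran‑3‑carbaldehyde | O=C[C@@]1(CC=C)C(=O)O[C@H](c2ccc(OC)c(OC)c2)[C@H]1C | intermediate
10 | methoxyacetone | COCC(C)=O | starting material
11 | (Z)‑1‑methoxy‑2‑(trimethylsilyloxy)prop‑1‑ene | CO/C=C(/C)O[Si](C)(C)C | intermediate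
12 | (3S,4S,5S)‑3‑allyl‑5‑(3,4‑dimethoxyphenyl)‑3‑(1‑hydroxy‑2‑methoxy‑3‑oxobutyl)‑4‑methyldihydrofuran‑2(3H)‑one (side‑chain centres unassigned) | CC(=O)C(OC)C(O)[C@@]1(CC=C)C(=O)O[C@H](c2ccc(OC)c(OC)c2)[C@H]1C | intermediate
13 | (4S)‑4‑allyl‑4‑[(1S,2S)‑1‑(3,4‑dimethoxyphenyl)‑1‑hydroxypropan‑2‑yl]‑5‑hydroxy‑6‑methoxycyclohexane‑1,3‑dione (C5, C6 of the ring unassigned) | O=C1CC(=O)C(OC)C(O)[C@]1(CC=C)[C@H](C)[C@H](O)c1ccc(OC)c(OC)c1 | intermediate
14 | (1S,5S,6R,7R)‑5‑allyl‑7‑(3,4‑dimethoxyphenyl)‑4‑hydroxy‑3‑methoxy‑6‑methylbicyclo[3.2.1]octane‑2,8‑dione (C3, C4 unassigned) | C=CC[C@]12C(O)C(OC)C(=O)[C@H](C1=O)[C@H](c1ccc(OC)c(OC)c1)[C@H]2C | intermediate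
15 | Kadsurenin D, (1S,5S,6R,7R)‑5‑allyl‑7‑(3,4‑dimethoxyphenyl)‑3‑methoxy‑6‑methylbicyclo[3.2.1]oct‑3‑ene‑2,8‑dione | C=CC[C@]12C=C(OC)C(=O)[C@H](C1=O)[C@H](c1ccc(OC)c(OC)c1)[C@H]2C | target

Total step count: 8. Longest linear sequence: 7 (steps 1–5, 7, 8); step 6 is a one‑step side branch.

Steps most likely to fail

1. Step 8. Retro‑aldol fragmentation of the lithium aldolate may outrun the acyl transfer. In the acid stage the benzylic cation may lose the C6 proton and re‑protonate, eroding the C6 configuration, or the sequence may stall at O‑alkylated or undehydrated material. The fallback sets out from 12 and comes back at 15. The carbinol is first masked with Et3SiOSO2CF3 and 2,6‑lutidine as the triethylsilyl ether F1. LiN(SiMe3)2 in THF (−78 to 0 °C) then effects the acyl transfer on the protected substrate, and the cyclic 1,3‑dione F2 is isolated. The cation stage is run separately under thermodynamic control (p‑TsOH, benzene, 60 °C), which should remove the silyl group, dehydrate and close the bicycle to 15.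

2. Step 5. Facial selectivity may be poor in the outer‑sphere attack of the planar enolate on the allylpalladium species, and O‑allylation or methoxide‑induced deformylation of the quaternary aldehyde may compete. The fallback sets out from 8 and comes back at 9. Compound 8 is O‑allylated with allyl bromide and K2CO3 in acetone to the allyl enol ether F3. Heating F3 in toluene at 110 °C should then deliver the allyl group to C3 by a base‑free Claisen rearrangement, a concerted suprafacial transfer to the face anti to the 4‑methyl group.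

3. Step 7. Addition to the neopentyl‑type aldehyde may be slow, the Lewis acid may induce deformylation or ionise the benzylic lactone C–O bond, and regioisomeric enol silane from step 6 may be carried over. The fallback sets out from 9 and comes back at 12. Allyl 4‑methoxy‑3‑oxobutanoate F4 is made from commercial methyl 4‑methoxy‑3‑oxobutanoate and allyl alcohol by transesterification. Its dianion (NaH, then n‑BuLi, THF, −78 °C) should add to 9 through the methoxy‑bearing γ‑carbon only, giving the β‑keto ester adduct F5. Pd(PPh3)4 with morpholine at room temperature then removes the allyl ester with decarboxylation to give 12.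

Further compounds
F1 | step 8 | (3S,4S,5S)‑3‑allyl‑5‑(3,4‑dimethoxyphenyl)‑3‑[2‑methoxy‑3‑oxo‑1‑(triethylsilyloxy)butyl]‑4‑methyldihydrofuran‑2(3H)‑one | CC(=O)C(OC)C(O[Si](CC)(CC)CC)[C@@]1(CC=C)C(=O)O[C@H](c2ccc(OC)c(OC)c2)[C@H]1C
F2 | step 8 | (4S)‑4‑allyl‑4‑[(1S,2S)‑1‑(3,4‑dimethoxyphenyl)‑1‑hydroxypropan‑2‑yl]‑6‑methoxy‑5‑(triethylsilyloxy)cyclohexane‑1,3‑dione | O=C1CC(=O)C(OC)C(O[Si](CC)(CC)CC)[C@]1(CC=C)[C@H](C)[C@H](O)c1ccc(OC)c(OC)c1
F3 | step 5 | (E,4S,5S)‑3‑[(allyloxy)methylidene]‑5‑(3,4‑dimethoxyphenyl)‑4‑methyldihydrofuran‑2(3H)‑one | C=CCO/C=C1\[C@H](C)[C@@H](c2ccc(OC)c(OC)c2)OC1=O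
F4 | step 7 | allyl 4‑methoxy‑3‑oxobutanoate | COCC(=O)CC(=O)OCC=C
F5 | step 7 | allyl 5‑[(3S,4S,5S)‑3‑allyl‑5‑(3,4‑dimethoxyphenyl)‑4‑methyl‑2‑oxotetrahydrofuran‑3‑yl]‑5‑hydroxy‑4‑methoxy‑3‑oxopentanoate | C=CCOC(=O)CC(=O)C(OC)C(O)[C@@]1(CC=C)C(=O)O[C@H](c2ccc(OC)c(OC)c2)[C@H]1C
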